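**Retrosynthetic overview**
- Target ⇐ side-chain oxirane (Shi epoxidation) ⇐ ring oxirane (epoxidation directed by C2–OH) ⇐ diangelate ⇐ triol (one double esterification).
- Triol ⇐ ring-expanding 1,2-shift of the ring alkenyl carbon C7 from silicon to C8 (five-membered oxasilole → six-membered oxasilinane; forms C7–C8, sets C8), then C–Si oxidation.
- Oxasilole ⇐ silicon-tethered vinyl-radical cyclisation onto a cis-diene-diol (forms C1–C7, sets C1 cis to the C2 oxygen).
- Diene-diol ⇐ 4-iodotoluene by enzymatic cis-dihydroxylation (sets C2 and C3), then deiodination.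
- Ring order: carbocycle taken from the arene → temporary oxasilole → oxasilinane (ring expansion) → ring oxirane → side-chain oxirane.

Assumption (atom labels used throughout): ring C1 bears the side chain, C2 the free OH, C3 the O-angelate, C4 the methyl, then C5 and C6; side chain C7 (=C14H2), C8 (O-angelate), C9, C10, C11; all ring substituents (except the C4 methyl) and the ring oxirane oxygen lie on one face (α).

**Step 1**
Reactants: 1 4-iodotoluene
Product: 2 (1S,2S)-3-iodo-6-methylcyclohexa-3,5-diene-1,2-diol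
Conditions: Pseudomonas putida UV4 whole cells (toluene dioxygenase), glucose, air, phosphate buffer pH 7, 30 °C; EtOAc extraction, recrystallisation
Reagents that add atoms: dioxygen (O=O)
Why: Enzymatic arene cis-dihydroxylation takes place at the 2,3-bond next to the larger iodine substituent, so both carbinol centres (future C2 and C3) are set in the sense opposite to that obtained from toluene itself, and recrystallisation of the crystalline diol raises the ee.

**Step 2**
Reactants: 2 (1S,2S)-3-iodo-6-methylcyclohexa-3,5-diene-1,2-diol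
Product: 3 (1R,2S)-3-methylcyclohexa-3,5-diene-1,2-diol
Conditions: Bu3SnH, Et3B (cat.), air, THF, 0 °C to rt
Reagents that add atoms: none
Why: Radical hydrodeiodination with tin hydride cleaves only the weak vinyl C–I bond and leaves the diene and both stereocentres untouched.

**Step 3**
Reactants: 4 chlorodimethylvinylsilane
Product: 6 (1-bromoethenyl)(diethylamino)dimethylsilane, via (1,2-dibromoethyl)chlorodimethylsilane 5 (not isolated)
Conditions: Br2, CH2Cl2, −78 °C; then Et2NH (3.5 equiv), Et2O, reflux; filtration, distillation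
Reagents that add atoms: bromine (BrBr); diethylamine (CCNCC)
Why: Bromination–dehydrobromination: bromine adds to the vinylsilane and diethylamine removes HBr through the acidic α-silyl hydrogen while replacing Si–Cl by Si–NEt2, which gives a neutral silylating agent.

**Step 4**
Reactants: 3 (1R,2S)-3-methylcyclohexa-3,5-diene-1,2-diol; 6 (1-bromoethenyl)(diethylamino)dimethylsilane
Product: 8 (5R,6S)-5-{[(1-bromoethenyl)dimethylsilyl]oxy}-1-methyl-6-[(trimethylsilyl)oxy]cyclohexa-1,3-diene, via C2 mono-silyl ether 7 (not isolated)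
Conditions: 6 (1.05 equiv), CH2Cl2, −40 to 0 °C; then TMSCl, imidazole, 0 °C
Reagents that add atoms: chlorotrimethylsilane (C[Si](C)(C)Cl)
Why: Regioselective silyl ether formation: the aminosilane silylates the less hindered C2–OH (next to the unsubstituted diene CH, away from the methyl) under neutral conditions that spare the acid-sensitive diene-diol, and TMSCl then caps C3–OH.

**Step 5**
Reactants: 8 (5R,6S)-5-{[(1-bromoethenyl)dimethylsilyl]oxy}-1-methyl-6-[(trimethylsilyl)oxy]cyclohexa-1,3-diene
Product: 9 (3aR,7S,7aR)-2,2,6-trimethyl-3-methylidene-7-[(trimethylsilyl)oxy]-2,3,3a,4,7,7a-hexahydro-1,2-benzoxasilole (cis-fused)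
Conditions: Bu3SnH (slow addition), Et3B (cat.), air, toluene, rt
Reagents that add atoms: none
Why: Silicon-tethered 5-exo-trig vinyl-radical cyclisation onto the diene terminus C1 can only give the cis-fused five-membered ring, which puts C7 on the face of the C2 oxygen (sets C1), and the resulting allyl radical takes hydrogen at the less hindered C6 to leave the trisubstituted C4=C5 alkene.

**Step 6**
Reactants: 10 4-methylpent-3-en-1-ol
Product: 11 4-methylpent-3-en-1-yl 2,4,6-triisopropylbenzoate
Conditions: 2,4,6-triisopropylbenzoyl chloride, Et3N, DMAP (cat.), CH2Cl2, 40 °C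
Reagents that add atoms: 2,4,6-triisopropylbenzoyl chloride (CC(C)c1cc(C(C)C)c(C(Cl)=O)c(C(C)C)c1)
Why: Esterification with the hindered aroyl chloride installs the group that later directs α-lithiation and serves as the leaving group.

**Step 7**
Reactants: 11 4-methylpent-3-en-1-yl 2,4,6-triisopropylbenzoate; 9 (3aR,7S,7aR)-2,2,6-trimethyl-3-methylidene-7-[(trimethylsilyl)oxy]-2,3,3a,4,7,7a-hexahydro-1,2-benzoxasilole
Product: 15 (1R,2S,6S)-6-[(3S)-3-hydroxy-6-methylhepta-1,5-dien-2-yl]-3-methylcyclohex-3-ene-1,2-diol, via α-lithio benzoate 12 (not isolated), via pentacoordinate lithium silicate 13 (not isolated), via ring-expanded oxasilinane 14 (not isolated)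
Conditions: 11, s-BuLi, (+)-sparteine, Et2O, −78 °C, 5 h; then 9, −78 °C to 35 °C; then KF, KHCO3, 30% H2O2, THF–MeOH, rt
Reagents that add atoms: hydrogen peroxide (OO)
Why: Proposed new method: the configurationally stable (R)-α-lithio benzoate 12 (sparteine-mediated Hoppe deprotonation) should add with retention to the strained, Lewis-acidic five-membered alkoxysilane 9 to give silicate 13, whose alkenyl carbon C7 (an sp2 carbon migrating in preference to methyl) then shifts from Si to C8 anti to the departing hindered benzoate (inversion at C8), expanding the oxasilole to the six-membered oxasilinane 14 before stereoretentive Tamao–Fleming oxidation gives (8S)-15; this is a silicon counterpart of the lithiation–borylation 1,2-metallate rearrangement, the closest known reactions being boronate 1,2-shifts of lithiated carbamates and benzoates and alkoxide-induced 1,2-aryl or 1,2-vinyl shifts from silicon in α-halo silanes.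

**Step 8**
Reactants: 15 (1R,2S,6S)-6-[(3S)-3-hydroxy-6-methylhepta-1,5-dien-2-yl]-3-methylcyclohex-3-ene-1,2-diol; 16 angelic acid
Product: 18 (1S,5S,6R)-6-hydroxy-2-methyl-5-{(3S)-6-methyl-3-[(Z)-2-methylbut-2-enoyloxy]hepta-1,5-dien-2-yl}cyclohex-2-en-1-yl (Z)-2-methylbut-2-enoate, via angeloyl trichlorobenzoyl anhydride 17 (not isolated)
Conditions: 16 (2.4 equiv), 2,4,6-trichlorobenzoyl chloride, Et3N, toluene, rt; then 15, toluene, 70 °C (no DMAP)
Reagents that add atoms: none
Why: Yamaguchi-type mixed-anhydride esterification without a nucleophilic catalyst transfers the angeloyl group without Z-to-E isomerisation to the two accessible hydroxyls (allylic C8–OH and pseudo-equatorial allylic C3–OH), while the axial C2–OH flanked by two substituents stays free.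

**Step 9**
Reactants: 18 (1S,5S,6R)-6-hydroxy-2-methyl-5-{(3S)-6-methyl-3-[(Z)-2-methylbut-2-enoyloxy]hepta-1,5-dien-2-yl}cyclohex-2-en-1-yl (Z)-2-methylbut-2-enoate
Product: 19 the 4,5-epoxide of 18, oxirane oxygen cis to C2–OH (C1 S, C2 R, C3 R, C4 S, C5 S, C8 S)
Conditions: VO(acac)2 (5 mol %), t-BuOOH, CH2Cl2, 0 °C to rt
Reagents that add atoms: tert-butyl hydroperoxide (CC(C)(C)OO)
Why: Vanadium-catalysed hydroxyl-directed epoxidation: the axial homoallylic C2–OH delivers the peroxide to the α face of the electron-rich C4=C5 alkene (sets C4 and C5), while the ester-deactivated C7=C14 alkene and the undirected C10=C11 alkene react much more slowly.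

**Step 10**
Reactants: 19 the 4,5-epoxide of 18
Product: 20 CNP0296086.3 (C1 S, C2 R, C3 R, C4 S, C5 S, C8 S, C10 R)
Conditions: D-fructose-derived Shi ketone (0.3 equiv), KHSO5 (Oxone), K2CO3, Bu4NHSO4, MeCN–dimethoxymethane–aqueous buffer (pH 10), 0 °C
Reagents that add atoms: potassium peroxymonosulfate ([K+].[O-]S(=O)(=O)OO)
Why: Shi asymmetric epoxidation attacks the only remaining electron-rich trisubstituted alkene through the spiro transition state that gives the 10R oxirane, the 1,1-disubstituted allylic-ester alkene and the angelates being too electron-poor.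

**Compound list**
1 | 4-iodotoluene | Cc1ccc(I)cc1 | starting material
2 | (1S,2S)-3-iodo-6-methylcyclohexa-3,5-diene-1,2-diol | IC1=CC=C(C)[C@H](O)[C@@H]1O | intermediate
3 | (1R,2S)-3-methylcyclohexa-3,5-diene-1,2-diol | C1=CC=C(C)[C@H](O)[C@@H]1O | intermediate
4 | chlorodimethylvinylsilane | C=C[Si](C)(C)Cl | starting material
5 | (1,2-dibromoethyl)chlorodimethylsilane (racemic) | C[Si](C)(Cl)C(Br)CBr | intermediate
6 | (1-bromoethenyl)(diethylamino)dimethylsilane | C=C(Br)[Si](C)(C)N(CC)CC | intermediate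
7 | (1S,6R)-6-{[(1-bromoethenyl)dimethylsilyl]oxy}-2-methylcyclohexa-2,4-dien-1-ol | C1=CC=C(C)[C@H](O)[C@@H]1O[Si](C)(C)C(Br)=C | intermediate
8 | (5R,6S)-5-{[(1-bromoethenyl)dimethylsilyl]oxy}-1-methyl-6-[(trimethylsilyl)oxy]cyclohexa-1,3-diene | C1=CC=C(C)[C@H](O[Si](C)(C)C)[C@@H]1O[Si](C)(C)C(Br)=C | intermediate
9 | (3aR,7S,7aR)-2,2,6-trimethyl-3-methylidene-7-[(trimethylsilyl)oxy]-2,3,3a,4,7,7a-hexahydro-1,2-benzoxasilole | C=C1[C@@H]2CC=C(C)[C@H](O[Si](C)(C)C)[C@@H]2O[Si]1(C)C | intermediate
10 | 4-methylpent-3-en-1-ol | CC(C)=CCCO | starting material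
11 | 4-methylpent-3-en-1-yl 2,4,6-triisopropylbenzoate | CC(C)=CCCOC(=O)c1c(C(C)C)cc(C(C)C)cc1C(C)C | intermediate
12 | (R)-1-lithio-4-methylpent-3-en-1-yl 2,4,6-triisopropylbenzoate (sparteine complex) | [Li][C@@H](OC(=O)c1c(C(C)C)cc(C(C)C)cc1C(C)C)CC=C(C)C | intermediate
13 | lithium silicate: 9 carrying at silicon the (R)-4-methyl-1-[(2,4,6-triisopropylbenzoyl)oxy]pent-3-en-1-yl group | C=C1[C@@H]2CC=C(C)[C@H](O[Si](C)(C)C)[C@@H]2O[Si-]1(C)(C)[C@H](CC=C(C)C)OC(=O)c1c(C(C)C)cc(C(C)C)cc1C(C)C.[Li+] | intermediate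
14 | (3S,4aS,8S,8aR)-2,2,7-trimethyl-4-methylidene-3-(3-methylbut-2-en-1-yl)-8-[(trimethylsilyl)oxy]-3,4,4a,5,8,8a-hexahydro-2H-1,2-benzoxasiline | C=C1[C@@H]2CC=C(C)[C@H](O[Si](C)(C)C)[C@@H]2O[Si](C)(C)[C@H]1CC=C(C)C | intermediate
15 | (1R,2S,6S)-6-[(3S)-3-hydroxy-6-methylhepta-1,5-dien-2-yl]-3-methylcyclohex-3-ene-1,2-diol | C=C([C@H](CC=C(C)C)O)[C@@H]1CC=C(C)[C@H](O)[C@@H]1O | intermediate
16 | angelic acid, (Z)-2-methylbut-2-enoic acid | C/C=C(/C)C(=O)O | starting material
17 | (Z)-2-methylbut-2-enoic 2,4,6-trichlorobenzoic anhydride | C/C=C(/C)C(=O)OC(=O)c1c(Cl)cc(Cl)cc1Cl | intermediate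
18 | (1S,5S,6R)-6-hydroxy-2-methyl-5-{(3S)-6-methyl-3-[(Z)-2-methylbut-2-enoyloxy]hepta-1,5-dien-2-yl}cyclohex-2-en-1-yl (Z)-2-methylbut-2-enoate | C=C([C@H](CC=C(C)C)OC(=O)/C(C)=C\C)[C@@H]1CC=C(C)[C@H](OC(=O)/C(C)=C\C)[C@@H]1O | intermediate
19 | 4,5-epoxide of 18, oxirane cis to C2–OH (C1 S, C2 R, C3 R, C4 S, C5 S, C8 S) | C=C([C@H](CC=C(C)C)OC(=O)/C(C)=C\C)[C@@H]1C[C@@H]2O[C@]2(C)[C@H](OC(=O)/C(C)=C\C)[C@@H]1O | intermediate
20 | CNP0296086.3 | C=C([C@H](C[C@H]1OC1(C)C)OC(=O)/C(C)=C\C)[C@@H]1C[C@@H]2O[C@]2(C)[C@H](OC(=O)/C(C)=C\C)[C@@H]1O | target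

**Step count**
Total: 10 steps. Longest linear sequence: 8 steps (steps 1, 2, 4, 5, 7, 8, 9, 10).

**Steps most likely to fail, and fallbacks**

Step 7 (the proposed silicon 1,2-shift). If the silicate does not rearrange, known chemistry replaces it. The fallback sets out from 9: ipso-iododesilylation with N-iodosuccinimide in MeCN at 0 °C and a KF/MeOH work-up give (1R,2S,6R)-6-(1-iodoethenyl)-3-methylcyclohex-3-ene-1,2-diol F1. Dess–Martin oxidation of 10 gives 4-methylpent-3-enal F2. Nozaki–Hiyama–Kishi coupling of the two (CrCl2, NiCl2 cat., chiral sulfonamide ligand, THF) comes back to the route at 15, the C8 epimers being separated by chromatography if needed.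

Step 8 (double esterification that must spare C2–OH). If C2–OH is acylated or mixtures form, the order of events is changed so that the C2 oxygen stays bound to silicon. The fallback sets out from 14, isolated from step 7 before the oxidative work-up. K2CO3 in MeOH removes the trimethylsilyl group to give the C3-hydroxy oxasilinane F3. Anhydride 17 acylates its only free hydroxyl to give the C3-angeloyl oxasilinane F4. Tamao–Fleming oxidation (KF, KHCO3, H2O2) gives the 2,8-diol 3-angelate F5. One equivalent of 17 then esterifies the unhindered allylic C8–OH, and the route is rejoined at 18.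

Step 9 (directed epoxidation by a hindered homoallylic OH with a second alkene in reach). If it is slow or attacks C7=C14, the ring oxirane is made last through a halohydrin. The fallback sets out from 18: Shi epoxidation under the conditions of step 10 first gives the (10R)-10,11-epoxy diangelate F6. NBS in aqueous THF at 0 °C puts bromine on the less hindered β face of C4=C5 and water on C4 from the α face to give the trans-bromohydrin F7. Ag2O or K2CO3 in acetone closes the α-oxirane and arrives at 20.

**Further compounds**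
F1 | step 7 | (1R,2S,6R)-6-(1-iodoethenyl)-3-methylcyclohex-3-ene-1,2-diol | C=C(I)[C@@H]1CC=C(C)[C@H](O)[C@@H]1O
F2 | step 7 | 4-methylpent-3-enal | CC(C)=CCC=O
F3 | step 8 | (3S,4aS,8S,8aR)-2,2,7-trimethyl-4-methylidene-3-(3-methylbut-2-en-1-yl)-3,4,4a,5,8,8a-hexahydro-2H-1,2-benzoxasilin-8-ol | C=C1[C@@H]2CC=C(C)[C@H](O)[C@@H]2O[Si](C)(C)[C@H]1CC=C(C)C
F4 | step 8 | (Z)-2-methylbut-2-enoate ester of F3 at C3–OH | C=C1[C@@H]2CC=C(C)[C@H](OC(=O)/C(C)=C\C)[C@@H]2O[Si](C)(C)[C@H]1CC=C(C)C
F5 | step 8 | (1S,5S,6R)-6-hydroxy-5-[(3S)-3-hydroxy-6-methylhepta-1,5-dien-2-yl]-2-methylcyclohex-2-en-1-yl (Z)-2-methylbut-2-enoate | C=C([C@H](CC=C(C)C)O)[C@@H]1CC=C(C)[C@H](OC(=O)/C(C)=C\C)[C@@H]1O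
F6 | step 9 | (10R)-10,11-epoxide of 18 with the C4=C5 alkene intact | C=C([C@H](C[C@H]1OC1(C)C)OC(=O)/C(C)=C\C)[C@@H]1CC=C(C)[C@H](OC(=O)/C(C)=C\C)[C@@H]1O
F7 | step 9 | bromohydrin of F6: C4–OH on the α face, C5–Br on the β face | C=C([C@H](C[C@H]1OC1(C)C)OC(=O)/C(C)=C\C)[C@@H]1C[C@@H](Br)[C@](C)(O)[C@H](OC(=O)/C(C)=C\C)[C@@H]1O
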